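**Retrosynthetic overview**

- Feature: in ring B, C1' (the carbon bonded to C2 of ring C) lies between two oxygen-bearing carbons, C2' (OH) and C6' (OMe). A vinylketene–ynol ether benzannulation gives exactly this pattern when the alkyne substituent is the chromanyl C2.
- Key disconnection: ring B is opened at C1'–C6' and C2'–C3' (ketene–alkyne [2+2]) and at C5'–C6' (6π closure), leading back to cyclobutenone and a (2S)-2-(silyloxyethynyl)chromanone ketal. The phenol/silyl ether pair formed allows one clean O-methylation.
- The siloxyalkyne comes from the (2S)-2-ethynyl ketal by acetylide oxidation and O-silylation. C2 is set by copper-catalysed enantioselective alkynylation of a 5-benzyloxy-6,7,8-trimethoxychromone.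
- The chromone is built from 1,2,3,4-tetramethoxybenzene by hydroxylation, ortho-acylation and enaminone cyclisation. O5 is changed there from methyl to benzyl, so that no Lewis acid is needed once the electron-rich, ionisable C2-aryl ether exists.
- Ring order: A (bought), C (step 3), B (step 12). End game: O-methylation, hydrogenolysis, desilylation with ketal hydrolysis.

Key step: step 12

Remark: the antipode of the alkynylation ligand is chosen so that the 2S product forms; its sense of induction is to be confirmed on the first alkynyl ketone before material is carried on.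

**Route**

Step 1
Reactants: 1 1,2,3,4-tetramethoxybenzene
Product: 4 2,3,4,5-tetramethoxyphenol, via aryllithium 2 (not isolated), via lithium aryltrimethoxyborate 3 (not isolated)
Conditions: n-BuLi, TMEDA, THF, 0 °C to rt; B(OMe)3, −78 °C to rt; AcOH, 30% H2O2, 0 °C to rt
Reagents that add atoms: hydrogen peroxide, OO
Why: Directed ortho-lithiation beside a methoxy group (the two ring hydrogens are equivalent), borylation and boronate oxidation (1,2-aryl shift from boron to peroxide oxygen) should give the phenol as a single isomer.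

Step 2
Reactants: 4 2,3,4,5-tetramethoxyphenol
Product: 5 1-(2-hydroxy-3,4,5,6-tetramethoxyphenyl)ethan-1-one
Conditions: AcOH, BF3·OEt2, 90 °C; then H2O
Reagents that add atoms: acetic acid, CC(=O)O
Why: Boron trifluoride-mediated ortho-acylation of the phenol (Friedel–Crafts/Fries type) can occur only at the single unsubstituted ring position, which is ortho to the hydroxyl.

Step 3
Reactants: 5 1-(2-hydroxy-3,4,5,6-tetramethoxyphenyl)ethan-1-one
Product: 7 5,6,7,8-tetramethoxy-4H-chromen-4-one, via enaminone 6 (not isolated)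
Conditions: DMF-DMA, toluene, 100 °C; then conc. HCl, CH2Cl2, rt
Reagents that add atoms: N,N-dimethylformamide dimethyl acetal, COC(OC)N(C)C
Why: Condensation of the methyl ketone with the amide acetal gives the enaminone, and acid-promoted addition–elimination by the ortho phenol with loss of dimethylamine closes ring C (enaminone chromone synthesis).

Step 4
Reactants: 7 5,6,7,8-tetramethoxy-4H-chromen-4-one
Product: 8 5-hydroxy-6,7,8-trimethoxy-4H-chromen-4-one
Conditions: BCl3 (1.1 equiv), CH2Cl2, −78 to 0 °C; then H2O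
Reagents that add atoms: none
Why: Chelation-directed ether cleavage, in which boron bound to the C4 carbonyl removes only the peri C5 methyl group, is done here because the molecule has no stereocentre and no ionisable benzylic C–O bond yet.

Step 5
Reactants: 8 5-hydroxy-6,7,8-trimethoxy-4H-chromen-4-one
Product: 9 5-(benzyloxy)-6,7,8-trimethoxy-4H-chromen-4-one
Conditions: BnBr, K2CO3, DMF, 60 °C
Reagents that add atoms: benzyl bromide, BrCc1ccccc1
Why: Williamson etherification of the hydrogen-bonded C5 phenol installs a group that survives all later steps and leaves by neutral hydrogenolysis.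

Step 6
Reactants: 9 5-(benzyloxy)-6,7,8-trimethoxy-4H-chromen-4-one; 10 trimethylsilylacetylene
Product: 13 (S)-5-(benzyloxy)-6,7,8-trimethoxy-2-[(trimethylsilyl)ethynyl]chroman-4-one, via silyloxybenzopyrylium triflate 11 (not isolated), via silyl enol ether 12 (not isolated)
Conditions: TMSOTf, CH2Cl2–toluene, 0 °C; 10, CuI (10 mol%), chiral P,N ligand (StackPhos type), i-Pr2NEt, −40 °C; then 1 M HCl
Reagents that add atoms: none
Why: Copper-catalysed enantioselective alkynylation of a chromone through its 4-silyloxybenzopyrylium ion, in which the ligand on the copper acetylide controls the face of attack at C2 (catalyst control, antipode chosen for 2S), and mild acid frees the ketone from the enol ether without touching the C-silyl group.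

Step 7
Reactants: 13 (S)-5-(benzyloxy)-6,7,8-trimethoxy-2-[(trimethylsilyl)ethynyl]chroman-4-one
Product: 14 (S)-5-(benzyloxy)-6,7,8-trimethoxy-2-[(trimethylsilyl)ethynyl]spiro[chromane-4,2'-[1,3]dioxolane]
Conditions: TMSOCH2CH2OTMS, TMSOTf (5 mol%), CH2Cl2, −78 to −20 °C; pyridine quench
Reagents that add atoms: 1,2-bis(trimethylsilyloxy)ethane, C[Si](C)(C)OCCO[Si](C)(C)C
Why: Noyori ketalisation under aprotic conditions masks C4, so that no enolate and hence no retro-oxa-Michael opening of ring C (which would racemise C2) can arise in the basic steps that follow.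

Step 8
Reactants: 14 (S)-5-(benzyloxy)-6,7,8-trimethoxy-2-[(trimethylsilyl)ethynyl]spiro[chromane-4,2'-[1,3]dioxolane]
Product: 15 (S)-5-(benzyloxy)-2-ethynyl-6,7,8-trimethoxyspiro[chromane-4,2'-[1,3]dioxolane]
Conditions: K2CO3, MeOH–THF, rt
Reagents that add atoms: none
Why: Base-catalysed methanolysis of the alkynyl C–Si bond (protodesilylation) leaves ketal, benzyl ether and C2 untouched.

Step 9
Reactants: 15 (S)-5-(benzyloxy)-2-ethynyl-6,7,8-trimethoxyspiro[chromane-4,2'-[1,3]dioxolane]
Product: 18 (S)-5-(benzyloxy)-6,7,8-trimethoxy-2-[(triisopropylsilyloxy)ethynyl]spiro[chromane-4,2'-[1,3]dioxolane], via lithium acetylide 16 (not isolated), via lithium ynolate 17 (not isolated)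
Conditions: n-BuLi (1.0 equiv), THF, −78 °C; t-BuOOLi (from t-BuOOH, LiHMDS), −78 to 0 °C; TIPSOTf, −78 to 0 °C
Reagents that add atoms: tert-butyl hydroperoxide, CC(C)(C)OO; triisopropylsilyl triflate, CC(C)[Si](OS(=O)(=O)C(F)(F)F)(C(C)C)C(C)C
Why: Oxidation of a lithium acetylide by lithium tert-butyl peroxide (oxygen transfer to carbon with loss of tert-butoxide) gives the ynolate, which a bulky silyl triflate silylates on oxygen; this is the established acetylide route to siloxyalkynes.

Step 10
Reactants: 19 3-oxocyclobutane-1-carboxylic acid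
Product: 20 3-bromocyclobutan-1-one
Conditions: HgO, Br2, MgSO4, CH2Cl2, reflux
Reagents that add atoms: bromine, BrBr
Why: Hunsdiecker bromodecarboxylation (Cristol–Firth modification) proceeds through the acyl hypobromite and the cyclobutyl radical.

Step 11
Reactants: 20 3-bromocyclobutan-1-one
Product: 21 cyclobut-2-en-1-one
Conditions: n-Bu3N, rt; vacuum transfer into a −78 °C trap
Reagents that add atoms: none
Why: E1cB dehydrobromination of the β-bromo ketone gives the volatile enone, which is distilled from the ammonium salt and kept cold in solution to suppress polymerisation.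

Step 12
Reactants: 18 (S)-5-(benzyloxy)-6,7,8-trimethoxy-2-[(triisopropylsilyloxy)ethynyl]spiro[chromane-4,2'-[1,3]dioxolane]; 21 cyclobut-2-en-1-one
Product: 26 2-[(S)-5-(benzyloxy)-6,7,8-trimethoxyspiro[chromane-4,2'-[1,3]dioxolan]-2-yl]-3-(triisopropylsilyloxy)phenol, via vinylketene 22 (not isolated), via vinylcyclobutenone 23 (not isolated), via dienylketene 24 (not isolated), via cyclohexadienone 25 (not isolated)
Conditions: 21 (2–3 equiv, added in portions), toluene, 80 °C, sealed tube
Reagents that add atoms: none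
Why: Thermal 4π opening of 21 gives vinylketene 22, whose C=C=O unit adds [2+2] to the siloxyalkyne: the nucleophilic alkyne carbon (the one bonded to C2, later C1') bonds to the ketene carbonyl carbon (later C6'), and the siloxy-bearing carbon (later C2') bonds to the ketene α-carbon (later C3'), giving 23. Cyclobutenone 23 opens (4π) to dienylketene 24, ring B closes by 6π electrocyclisation between the ketene carbon and the terminal vinyl carbon (C5'–C6'), and dienone 25 tautomerises to the phenol. This is the Danheiser benzannulation, known for cyclobutenones with siloxyalkynes, which gives resorcinol monosilyl ethers carrying the alkyne substituent between the two oxygens. No stereocentre is formed: the ring CH of 23 is erased on opening, and C2 is a spectator that has no acidic or ionisable neighbour under neutral thermal conditions. The step needs the regioselectivity of the ketene–alkyne [2+2], which the oxygen-induced polarisation of the siloxyalkyne secures, and it needs capture of the ketene by the alkyne to outrun ketene self-reaction, which portionwise addition of 21 supports.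

Step 13
Reactants: 26 2-[(S)-5-(benzyloxy)-6,7,8-trimethoxyspiro[chromane-4,2'-[1,3]dioxolan]-2-yl]-3-(triisopropylsilyloxy)phenol
Product: 27 (S)-5-(benzyloxy)-6,7,8-trimethoxy-2-[2-methoxy-6-(triisopropylsilyloxy)phenyl]spiro[chromane-4,2'-[1,3]dioxolane]
Conditions: MeI, K2CO3, DMF, rt
Reagents that add atoms: iodomethane, CI
Why: Williamson methylation of the only free phenol gives a single methyl ether because the other B-ring oxygen is silylated, and ketal-masked ring C cannot open under base.

Step 14
Reactants: 27 (S)-5-(benzyloxy)-6,7,8-trimethoxy-2-[2-methoxy-6-(triisopropylsilyloxy)phenyl]spiro[chromane-4,2'-[1,3]dioxolane]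
Product: 28 (S)-6,7,8-trimethoxy-2-[2-methoxy-6-(triisopropylsilyloxy)phenyl]spiro[chromane-4,2'-[1,3]dioxolan]-5-ol
Conditions: H2 (1 atm), 10% Pd/C, EtOAc, rt
Reagents that add atoms: none
Why: Hydrogenolysis of the benzyl ether under neutral conditions frees the C5 hydroxyl while C4 is still a ketal, so no ketone is exposed to reduction and the hindered C2–O1 bond should stay intact.

Step 15
Reactants: 28 (S)-6,7,8-trimethoxy-2-[2-methoxy-6-(triisopropylsilyloxy)phenyl]spiro[chromane-4,2'-[1,3]dioxolan]-5-ol
Product: 30 (2S)-5-hydroxy-2-(2-hydroxy-6-methoxyphenyl)-6,7,8-trimethoxychroman-4-one, via diphenol ketal 29 (not isolated)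
Conditions: TBAF, THF, 0 °C; then 1 M HCl, rt
Reagents that add atoms: water, O
Why: Fluoride cleaves the aryl silyl ether while the ketone is still masked (no base-induced retro-oxa-Michael), and dilute aqueous acid then hydrolyses the electron-rich benzylic ketal, conditions under which the 2S centre should persist.

**Compound list**

1 | 1,2,3,4-tetramethoxybenzene | COc1ccc(OC)c(OC)c1OC | starting material
2 | (2,3,4,5-tetramethoxyphenyl)lithium | [Li]c1cc(OC)c(OC)c(OC)c1OC | intermediate
3 | lithium trimethoxy(2,3,4,5-tetramethoxyphenyl)borate | [Li+].CO[B-](OC)(OC)c1cc(OC)c(OC)c(OC)c1OC | intermediate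
4 | 2,3,4,5-tetramethoxyphenol | Oc1cc(OC)c(OC)c(OC)c1OC | intermediate
5 | 1-(2-hydroxy-3,4,5,6-tetramethoxyphenyl)ethan-1-one | CC(=O)c1c(O)c(OC)c(OC)c(OC)c1OC | intermediate
6 | (E)-3-(dimethylamino)-1-(2-hydroxy-3,4,5,6-tetramethoxyphenyl)prop-2-en-1-one | CN(C)/C=C/C(=O)c1c(O)c(OC)c(OC)c(OC)c1OC | intermediate
7 | 5,6,7,8-tetramethoxy-4H-chromen-4-one | O=c1ccoc2c(OC)c(OC)c(OC)c(OC)c12 | intermediate
8 | 5-hydroxy-6,7,8-trimethoxy-4H-chromen-4-one | O=c1ccoc2c(OC)c(OC)c(OC)c(O)c12 | intermediate
9 | 5-(benzyloxy)-6,7,8-trimethoxy-4H-chromen-4-one | O=c1ccoc2c(OC)c(OC)c(OC)c(OCc3ccccc3)c12 | intermediate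
10 | trimethylsilylacetylene | C#C[Si](C)(C)C | starting material
11 | 5-(benzyloxy)-6,7,8-trimethoxy-4-(trimethylsilyloxy)chromenylium triflate | C[Si](C)(C)Oc1cc[o+]c2c(OC)c(OC)c(OC)c(OCc3ccccc3)c12.[O-]S(=O)(=O)C(F)(F)F | intermediate
12 | (S)-5-(benzyloxy)-6,7,8-trimethoxy-4-(trimethylsilyloxy)-2-[(trimethylsilyl)ethynyl]-2H-chromene | C[Si](C)(C)C#C[C@@H]1C=C(O[Si](C)(C)C)c2c(OCc3ccccc3)c(OC)c(OC)c(OC)c2O1 | intermediate
13 | (S)-5-(benzyloxy)-6,7,8-trimethoxy-2-[(trimethylsilyl)ethynyl]chroman-4-one | C[Si](C)(C)C#C[C@@H]1CC(=O)c2c(OCc3ccccc3)c(OC)c(OC)c(OC)c2O1 | intermediate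
14 | (S)-5-(benzyloxy)-6,7,8-trimethoxy-2-[(trimethylsilyl)ethynyl]spiro[chromane-4,2'-[1,3]dioxolane] | C[Si](C)(C)C#C[C@@H]1CC2(OCCO2)c2c(OCc3ccccc3)c(OC)c(OC)c(OC)c2O1 | intermediate
15 | (S)-5-(benzyloxy)-2-ethynyl-6,7,8-trimethoxyspiro[chromane-4,2'-[1,3]dioxolane] | C#C[C@@H]1CC2(OCCO2)c2c(OCc3ccccc3)c(OC)c(OC)c(OC)c2O1 | intermediate
16 | lithium acetylide of 15 | [Li]C#C[C@@H]1CC2(OCCO2)c2c(OCc3ccccc3)c(OC)c(OC)c(OC)c2O1 | intermediate
17 | lithium ynolate, (S)-2-(lithiooxyethynyl) ketal | [Li]OC#C[C@@H]1CC2(OCCO2)c2c(OCc3ccccc3)c(OC)c(OC)c(OC)c2O1 | intermediate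
18 | (S)-5-(benzyloxy)-6,7,8-trimethoxy-2-[(triisopropylsilyloxy)ethynyl]spiro[chromane-4,2'-[1,3]dioxolane] | CC(C)[Si](C(C)C)(C(C)C)OC#C[C@@H]1CC2(OCCO2)c2c(OCc3ccccc3)c(OC)c(OC)c(OC)c2O1 | intermediate
19 | 3-oxocyclobutane-1-carboxylic acid | O=C1CC(C(=O)O)C1 | starting material
20 | 3-bromocyclobutan-1-one | O=C1CC(Br)C1 | intermediate
21 | cyclobut-2-en-1-one | O=C1C=CC1 | intermediate
22 | vinylketene (buta-1,3-dien-1-one) | C=CC=C=O | intermediate
23 | 2-[(S)-chroman-2-yl ketal]-3-(triisopropylsilyloxy)-4-vinylcyclobut-2-en-1-one (both configurations at the ring CH) | C=CC1C(=O)C([C@@H]2CC3(OCCO3)c3c(OCc4ccccc4)c(OC)c(OC)c(OC)c3O2)=C1O[Si](C(C)C)(C(C)C)C(C)C | intermediate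
24 | dienylketene, 2-[(S)-chroman-2-yl ketal]-3-(triisopropylsilyloxy)hexa-1,3,5-trien-1-one (ketene and vinyl cis) | O=C=C([C@@H]1CC2(OCCO2)c2c(OCc3ccccc3)c(OC)c(OC)c(OC)c2O1)/C(O[Si](C(C)C)(C(C)C)C(C)C)=C\C=C | intermediate
25 | 2-[(S)-chroman-2-yl ketal]-3-(triisopropylsilyloxy)cyclohexa-2,4-dien-1-one | O=C1CC=CC(O[Si](C(C)C)(C(C)C)C(C)C)=C1[C@@H]1CC2(OCCO2)c2c(OCc3ccccc3)c(OC)c(OC)c(OC)c2O1 | intermediate
26 | 2-[(S)-5-(benzyloxy)-6,7,8-trimethoxyspiro[chromane-4,2'-[1,3]dioxolan]-2-yl]-3-(triisopropylsilyloxy)phenol | CC(C)[Si](C(C)C)(C(C)C)Oc1cccc(O)c1[C@@H]1CC2(OCCO2)c2c(OCc3ccccc3)c(OC)c(OC)c(OC)c2O1 | intermediate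
27 | (S)-5-(benzyloxy)-6,7,8-trimethoxy-2-[2-methoxy-6-(triisopropylsilyloxy)phenyl]spiro[chromane-4,2'-[1,3]dioxolane] | COc1cccc(O[Si](C(C)C)(C(C)C)C(C)C)c1[C@@H]1CC2(OCCO2)c2c(OCc3ccccc3)c(OC)c(OC)c(OC)c2O1 | intermediate
28 | (S)-6,7,8-trimethoxy-2-[2-methoxy-6-(triisopropylsilyloxy)phenyl]spiro[chromane-4,2'-[1,3]dioxolan]-5-ol | COc1cccc(O[Si](C(C)C)(C(C)C)C(C)C)c1[C@@H]1CC2(OCCO2)c2c(O)c(OC)c(OC)c(OC)c2O1 | intermediate
29 | (S)-2-(2-hydroxy-6-methoxyphenyl)-6,7,8-trimethoxyspiro[chromane-4,2'-[1,3]dioxolan]-5-ol | COc1cccc(O)c1[C@@H]1CC2(OCCO2)c2c(O)c(OC)c(OC)c(OC)c2O1 | intermediate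
30 | (2S)-5-hydroxy-2-(2-hydroxy-6-methoxyphenyl)-6,7,8-trimethoxychroman-4-one | COc1cccc(O)c1[C@@H]1CC(=O)c2c(O)c(OC)c(OC)c(OC)c2O1 | target

**Step count**

Total: 15 steps. Longest linear sequence: 13 steps (steps 1–9 and 12–15); steps 10–11 form the two-step cyclobutenone branch.

**Steps most likely to fail, with fallbacks**

1. Step 12 (benzannulation). Dimerisation or polymerisation of cyclobutenone and of vinylketene may outrun capture by the hindered, branched siloxyalkyne, and surplus ketene may acylate the product phenol. The fallback sets out from 18 and returns at 26; it generates the same ketene photochemically at room temperature, at low stationary concentration, from a diazo ketone instead of from cyclobutenone. Commercial 2,3-dibromopropanoyl chloride would be treated with diazomethane to give 3,4-dibromo-1-diazobutan-2-one F1. Zinc dust would remove the two bromines to give 1-diazobut-3-en-2-one F2. Irradiation of F2 with 18 in 1,2-dichloroethane (photochemical Wolff rearrangement) should give vinylketene 22 and from it cyclobutenone 23; brief warming to 80 °C would then carry 23 through 24 and 25 to 26.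

2. Step 9 (siloxyalkyne formation). Oxygen transfer from the peroxide to the acetylide may be incomplete, the silyl triflate may open the ketal, or the ynolate may expel the C2 aryloxide on warming. The fallback sets out from 15 and returns at 18; it reaches the ynolate by carbenoid rearrangement and traps it with a silyl chloride, avoiding both peroxide and triflate. Oxidative bromohydration of the terminal alkyne (N-bromosuccinimide, aqueous acetonitrile, NaHCO3 buffer) should give (S)-2-(dibromoacetyl)-5-(benzyloxy)-6,7,8-trimethoxyspiro[chromane-4,2'-[1,3]dioxolane] F3. LiHMDS at −78 °C would form the dibromo enolate (deprotonation at CHBr2, not at C2). n-BuLi would then effect bromine–lithium exchange, and warming to 0 °C should trigger the Kowalski-type 1,2-shift of the chromanyl group to give ynolate 17. Triisopropylsilyl chloride would silylate 17 on oxygen to give 18. This fallback does not remove the risk of aryloxide loss from the ynolate, which is common to both entries.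

3. Step 6 (enantioselective alkynylation). Facial selectivity may be poor, or addition slow, because the pyrylium ion is strongly donor-stabilised and flanked by the peri benzyloxy group. The fallback sets out from 9 (with 10) and returns at 13; it replaces asymmetric catalysis by resolution. Pyrylium 11 would be treated with the copper acetylide of 10 without chiral ligand (CuI, i-Pr2NEt, then 1 M HCl) to give racemic 5-(benzyloxy)-6,7,8-trimethoxy-2-[(trimethylsilyl)ethynyl]chroman-4-one F4. Preparative chromatography on a chiral stationary phase would separate the enantiomers; the 2S enantiomer is 13.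

**Further compounds**

F1 | step 12 | 3,4-dibromo-1-diazobutan-2-one | BrCC(Br)C(=O)C=[N+]=[N-]
F2 | step 12 | 1-diazobut-3-en-2-one | C=CC(=O)C=[N+]=[N-]
F3 | step 9 | (S)-2-(dibromoacetyl)-5-(benzyloxy)-6,7,8-trimethoxyspiro[chromane-4,2'-[1,3]dioxolane] | BrC(Br)C(=O)[C@@H]1CC2(OCCO2)c2c(OCc3ccccc3)c(OC)c(OC)c(OC)c2O1
F4 | step 6 | racemic 5-(benzyloxy)-6,7,8-trimethoxy-2-[(trimethylsilyl)ethynyl]chroman-4-one | C[Si](C)(C)C#CC1CC(=O)c2c(OCc3ccccc3)c(OC)c(OC)c(OC)c2O1
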